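**Plan**

1. Locants: the bicyclic lactone is numbered as an octahydroindene (cyclopentane C1–C3, ring fusion C3a/C7a, C4 = methyl carbinol carbon, C7 = CHBr, 7a-carboxyl lactonised onto O–C4); ring A carries primed locants (C1′ carbinol, C3′ gem-dimethyl, C4′ CHBr).
2. Retrosynthesis cuts, in this order: C7–Br; the exocyclic C3–CH2 bond that joins the halves; in the right half C3–C3a together with the lactone O–C4 bond, then C7a–C1; in ring A C4′–Br, one C3′ methyl and the two Diels–Alder bonds.
3. Enabling feature: C1′(OH)–CH2 is the retron of a spiro-oxirane on ring A, whose ring strain is released by attack at its unsubstituted CH2, and C3 (between C2H2 and the ring-fusion C3a–H) can be held trigonal as the enol triflate of a cyclopentanone, so the bond is made as C(sp2)–CH2 with no stereocentre at stake.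
4. Forward: ring A from a Diels–Alder adduct (spiro-oxirane, then gem-dimethyl, then bromide); right half from a benzamide (Birch alkylation gives the six-membered ring, one acid-triggered Prins/lactonisation cascade closes the cyclopentane and the γ-lactone); nickel joins the halves; hydrogenation and a radical bromination finish.
5. Stereochemistry: C1′ from the catalyst-controlled Diels–Alder reaction (relayed through one SN2 inversion), C4′ by H-atom delivery anti to the axial methyl; C7a from the auxiliary-controlled Birch alkylation, C3a and C4 from the tether-enforced anti addition across the ring alkene, C3 from convex-face hydrogenation, C7 from bromine-atom transfer on the open lactone face.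

Key step: step 16

Assumption: the facial sense of the (S)-oxazaborolidinium catalyst in step 2 and of the (R)-prolinol-ether auxiliary in step 9 is taken as drawn (accepted pre-transition-state and chelated-enolate models); if either proved opposite, the enantiomeric catalyst or auxiliary would be used with no other change.

**Ring A fragment**

Step 1
Reactants: 1 3-methylbut-3-en-2-one
Product: 2 2-methyl-3-[(triisopropylsilyl)oxy]buta-1,3-diene
Conditions: i-Pr3SiOTf, Et3N, CH2Cl2, 0 °C
Reagents that add atoms: triisopropylsilyl trifluoromethanesulfonate, CC(C)[Si](C(C)C)(C(C)C)OS(=O)(=O)C(F)(F)F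
Why: O-silylation of the only enolisable position (the acetyl methyl) under soft-enolisation conditions gives the cross-conjugated 2-silyloxy diene (silyl dienol ether formation); no stereocentre is involved.

Step 2
Reactants: 2 2-methyl-3-[(triisopropylsilyl)oxy]buta-1,3-diene; 3 2-bromoprop-2-enal
Product: 4 (1R)-1-bromo-3-methyl-4-[(triisopropylsilyl)oxy]cyclohex-3-ene-1-carbaldehyde
Conditions: (S)-3,3-diphenyl-1-(o-tolyl)tetrahydro-1H,3H-pyrrolo[1,2-c][1,3,2]oxazaborole·HNTf2 (10 mol %), CH2Cl2, −78 °C
Reagents that add atoms: none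
Why: Catalytic enantioselective Diels–Alder reaction in which the silyloxy group directs the "para" regiochemistry (C(Br)CHO 1,4 to the enol-ether carbon and 1,3 to the methyl-bearing carbon) and the chiral boron cation, bound to the aldehyde, exposes one face of the dienophile and so sets the quaternary C1 stereocentre.

Step 3
Reactants: 4 (1R)-1-bromo-3-methyl-4-[(triisopropylsilyl)oxy]cyclohex-3-ene-1-carbaldehyde
Product: 6 (3S)-5-methyl-6-[(triisopropylsilyl)oxy]-1-oxaspiro[2.5]oct-5-ene, via bromo alcohol 5 (not isolated)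
Conditions: NaBH4, MeOH, −20 °C; then K2CO3, 23 °C
Reagents that add atoms: none
Why: NaBH4 reduces the aldehyde and the primary alkoxide then displaces the tertiary bromide in a 3-exo-tet closure with inversion at C1 (halohydrin-to-epoxide closure), so the Diels–Alder stereocentre is translated cleanly into the spiro centre of the oxirane.

Step 4
Reactants: 6 (3S)-5-methyl-6-[(triisopropylsilyl)oxy]-1-oxaspiro[2.5]oct-5-ene
Product: 8 (3S)-5,5-dimethyl-1-oxaspiro[2.5]octan-6-one, via ammonium enolate 7 (not isolated)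
Conditions: BnMe3NF (anhydrous), MeI, 4 Å sieves, THF, 0 → 23 °C
Reagents that add atoms: iodomethane, CI
Why: Anhydrous fluoride cleaves the Si–O bond to give the tetrasubstituted enolate regiospecifically, which is C-methylated at the methyl-bearing carbon (fluoride-promoted alkylation of a silyl enol ether) to install the gem-dimethyl group without creating a stereocentre.

Step 5
Reactants: 8 (3S)-5,5-dimethyl-1-oxaspiro[2.5]octan-6-one
Product: 10 (3S)-7,7-dimethyl-1-oxaspiro[2.5]oct-5-en-6-yl trifluoromethanesulfonate, via potassium enolate 9 (not isolated)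
Conditions: KN(SiMe3)2, THF, −78 °C; then PhNTf2
Reagents that add atoms: N-phenylbis(trifluoromethanesulfonimide), O=S(=O)(N(c1ccccc1)S(=O)(=O)C(F)(F)F)C(F)(F)F
Why: The ketone can enolise only towards its single α-CH2 group, so deprotonation and O-sulfonylation (enol triflate formation) give one regioisomer, the oxirane being inert to the hindered amide base at low temperature.

Step 6
Reactants: 10 (3S)-7,7-dimethyl-1-oxaspiro[2.5]oct-5-en-6-yl trifluoromethanesulfonate
Product: 11 (3S)-6-bromo-7,7-dimethyl-1-oxaspiro[2.5]oct-5-ene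
Conditions: Ni(cod)2 (10 mol %), LiBr, DMA/THF, 23 °C; K2CO3/MeOH work-up
Reagents that add atoms: lithium bromide, [Li+].[Br-]
Why: Nickel-catalysed triflate-to-halide exchange (oxidative addition of zerovalent nickel to the C–OTf bond, triflate/bromide exchange, C–Br reductive elimination) gives the alkenyl bromide, and any oxirane opened reversibly by bromide is reclosed by the basic work-up.

Step 7
Reactants: 11 (3S)-6-bromo-7,7-dimethyl-1-oxaspiro[2.5]oct-5-ene
Product: 12 (3S,6R)-6-bromo-5,5-dimethyl-1-oxaspiro[2.5]octane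
Conditions: Co(acac)2, t-BuOOH, Et3SiH, 1,4-cyclohexadiene, n-PrOH, 23 °C
Reagents that add atoms: none
Why: Hydrogen-atom-transfer reduction of an alkenyl halide, in which the cobalt hydride adds H• to the unsubstituted alkene carbon and the α-bromo radical, in the chair that keeps the oxirane oxygen axial and its CH2 equatorial, takes its second hydrogen from cyclohexadiene on the face anti to the neighbouring axial methyl, leaving bromine equatorial and cis to the oxirane oxygen (6R).

**Right half**

Step 8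
Reactants: 13 2-methoxy-5-methylbenzoic acid; 14 (2R)-2-(methoxymethyl)pyrrolidine
Product: 16 (2-methoxy-5-methylphenyl)[(2R)-2-(methoxymethyl)pyrrolidin-1-yl]methanone, via acid chloride 15 (not isolated)
Conditions: (COCl)2, DMF (cat.), CH2Cl2, 0 → 23 °C; then 14, Et3N, 0 °C
Reagents that add atoms: none
Why: Acid chloride formation and N-acylation of the secondary amine (amide formation) attach the chiral auxiliary.

Step 9
Reactants: 16 (2-methoxy-5-methylphenyl)[(2R)-2-(methoxymethyl)pyrrolidin-1-yl]methanone; 17 2-(2-bromoethyl)-1,3-dioxolane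
Product: 19 [(1S)-1-[2-(1,3-dioxolan-2-yl)ethyl]-2-methoxy-5-methylcyclohexa-2,5-dien-1-yl][(2R)-2-(methoxymethyl)pyrrolidin-1-yl]methanone, via potassium dienolate 18 (not isolated)
Conditions: K, NH3(l)/THF, t-BuOH (1 equiv), −78 °C; then 17, −78 °C
Reagents that add atoms: none
Why: Birch reduction of the benzamide gives the cross-conjugated potassium amide enolate, whose C-alkylation at the former ipso carbon occurs on the face dictated by the chelating methoxymethylpyrrolidine auxiliary (Birch reduction–alkylation), creating the quaternary stereocentre that becomes C7a.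

Step 10
Reactants: 19 [(1S)-1-[2-(1,3-dioxolan-2-yl)ethyl]-2-methoxy-5-methylcyclohexa-2,5-dien-1-yl][(2R)-2-(methoxymethyl)pyrrolidin-1-yl]methanone
Product: 22 (3R,3aR,4S,7aS)-3,4-dihydroxy-4-methyl-7-oxooctahydro-7aH-indene-7a-carboxylic acid 4,7a-lactone, via keto aldehyde 20 (not isolated), via iminium lactone salt 21 (not isolated)
Conditions: CF3CO2H/H2O (9:1), CH2Cl2, 0 → 23 °C; then aq. NaHCO3
Reagents that add atoms: water, O
Why: Aqueous acid hydrolyses the enol ether and the dioxolane, the protonated aldehyde is attacked by the ring alkene at its CH terminus (Prins cyclisation to the five-membered ring) and the tertiary cation is captured by the amide oxygen, the iminium ether being hydrolysed to the γ-lactone with loss of the auxiliary; because the aldehyde tether and the amide sit on opposite faces of the quaternary carbon the addition across the alkene is necessarily anti, which fixes C3a (cis ring fusion) and C4, while the carbinol configuration at C3 (expected exo, as drawn) is removed in step 14.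

Step 11
Reactants: 22 (3R,3aR,4S,7aS)-3,4-dihydroxy-4-methyl-7-oxooctahydro-7aH-indene-7a-carboxylic acid 4,7a-lactone
Product: 23 (3R,3aR,4S,7aS)-4-hydroxy-4-methyl-7-oxo-3-[(triethylsilyl)oxy]octahydro-7aH-indene-7a-carboxylic acid 4,7a-lactone
Conditions: Et3SiCl, imidazole, DMF, 0 °C
Reagents that add atoms: chlorotriethylsilane, CC[Si](Cl)(CC)CC
Why: Silylation of the only hydroxyl group (silyl ether protection) masks C3–OH while C7 is processed.

Step 12
Reactants: 23 (3R,3aR,4S,7aS)-4-hydroxy-4-methyl-7-oxo-3-[(triethylsilyl)oxy]octahydro-7aH-indene-7a-carboxylic acid 4,7a-lactone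
Product: 24 (3R,3aR,4S,7S,7aS)-4,7-dihydroxy-4-methyl-3-[(triethylsilyl)oxy]octahydro-7aH-indene-7a-carboxylic acid 4,7a-lactone
Conditions: NaBH4, MeOH/THF, −20 °C
Reagents that add atoms: none
Why: NaBH4 reduces the cyclohexanone but not the lactone (carbonyl reduction), and hydride should enter from the lactone-bridge face because the other face is blocked by C3 of the cyclopentane (1,3-diaxial), giving the axial alcohol drawn, whose configuration is in any case erased when C7 becomes a radical in step 18.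

Step 13
Reactants: 24 (3R,3aR,4S,7S,7aS)-4,7-dihydroxy-4-methyl-3-[(triethylsilyl)oxy]octahydro-7aH-indene-7a-carboxylic acid 4,7a-lactone
Product: 25 (3R,3aR,4S,7S,7aS)-4-hydroxy-7-[(methoxyoxalyl)oxy]-4-methyl-3-[(triethylsilyl)oxy]octahydro-7aH-indene-7a-carboxylic acid 4,7a-lactone
Conditions: ClC(O)CO2Me, Et3N, DMAP (cat.), CH2Cl2, 0 °C
Reagents that add atoms: methyl chlorooxoacetate, COC(=O)C(=O)Cl
Why: Acylation of the secondary alcohol with the acid chloride of monomethyl oxalate (esterification) installs the radical precursor as a methyl oxalate that tolerates the oxidation, enolisation and coupling steps that follow.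

Step 14
Reactants: 25 (3R,3aR,4S,7S,7aS)-4-hydroxy-7-[(methoxyoxalyl)oxy]-4-methyl-3-[(triethylsilyl)oxy]octahydro-7aH-indene-7a-carboxylic acid 4,7a-lactone
Product: 27 (3aS,4S,7S,7aS)-4-hydroxy-7-[(methoxyoxalyl)oxy]-4-methyl-3-oxooctahydro-7aH-indene-7a-carboxylic acid 4,7a-lactone, via free alcohol 26 (not isolated)
Conditions: CrO3, H2SO4, H2O/acetone, 0 °C
Reagents that add atoms: none
Why: Aqueous acid removes the triethylsilyl group and chromic acid oxidises the liberated secondary alcohol to the cyclopentanone (Jones oxidation) without touching the oxalate or the lactone.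

Step 15
Reactants: 27 (3aS,4S,7S,7aS)-4-hydroxy-7-[(methoxyoxalyl)oxy]-4-methyl-3-oxooctahydro-7aH-indene-7a-carboxylic acid 4,7a-lactone
Product: 29 (3aS,4S,7S,7aS)-4-hydroxy-7-[(methoxyoxalyl)oxy]-4-methyl-3-{[(trifluoromethyl)sulfonyl]oxy}-3a,4,5,6,7,7a-hexahydro-1H-indene-7a-carboxylic acid 4,7a-lactone, via potassium enolate 28 (not isolated)
Conditions: KN(SiMe3)2, THF, −78 °C; then PhNTf2
Reagents that add atoms: N-phenylbis(trifluoromethanesulfonimide), O=S(=O)(N(c1ccccc1)S(=O)(=O)C(F)(F)F)C(F)(F)F
Why: Kinetic deprotonation occurs at the accessible C2 methylene and not at the hindered ring-fusion C3a–H, and O-sulfonylation of the enolate (enol triflate formation) gives the C2=C3 enol triflate.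

**Union and completion**

Step 16
Reactants: 29 (3aS,4S,7S,7aS)-4-hydroxy-7-[(methoxyoxalyl)oxy]-4-methyl-3-{[(trifluoromethyl)sulfonyl]oxy}-3a,4,5,6,7,7a-hexahydro-1H-indene-7a-carboxylic acid 4,7a-lactone; 12 (3S,6R)-6-bromo-5,5-dimethyl-1-oxaspiro[2.5]octane
Product: 31 (3aS,4S,7S,7aS)-3-{[(1R,4R)-4-bromo-1-hydroxy-3,3-dimethylcyclohexyl]methyl}-4-hydroxy-7-[(methoxyoxalyl)oxy]-4-methyl-3a,4,5,6,7,7a-hexahydro-1H-indene-7a-carboxylic acid 4,7a-lactone, via iodohydrin 30 (not isolated)
Conditions: NiCl2(dme) (10 mol %), 2,2′-bipyridine, NaI (25 mol %), Et3N·HCl, Zn, N,N′-dimethylpropyleneurea, 23 °C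
Reagents that add atoms: none
Why: Iodide, with Et3NH+ as proton source, opens the oxirane of 12 by SN2 at its unsubstituted CH2, releasing the three-membered-ring strain and unmasking the tertiary alcohol without touching its configuration (iodohydrin 30); zerovalent nickel–bipyridine inserts into the C3–OTf bond of 29, a monovalent nickel species abstracts iodine from 30 to give the β-hydroxy primary radical, this is captured at nickel, and reductive elimination from trivalent nickel forges the C(sp2)–CH2 bond while zinc returns the catalyst. The closest known reaction type is the nickel-catalysed reductive cross-electrophile coupling of epoxides with aryl or alkenyl halides and triflates under iodide co-catalysis, which gives the same "linear" regiochemistry. No ring is closed and no stereocentre is created: C1′ is carried over from 12 because only the CH2–O bond breaks, and C3 is deliberately left trigonal so that step 17 can set it. The step needs regioselective opening at CH2 rather than at the spiro carbon, which the fully substituted spiro centre secures, and chemoselective activation of the primary C–I bond and the alkenyl triflate in the presence of the secondary C–Br bond and the oxalate ester, which the weaker unhindered C–I bond and the gem-dimethyl group flanking the bromide should secure.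

Step 17
Reactants: 31 (3aS,4S,7S,7aS)-3-{[(1R,4R)-4-bromo-1-hydroxy-3,3-dimethylcyclohexyl]methyl}-4-hydroxy-7-[(methoxyoxalyl)oxy]-4-methyl-3a,4,5,6,7,7a-hexahydro-1H-indene-7a-carboxylic acid 4,7a-lactone
Product: 32 (3R,3aS,4S,7S,7aS)-3-{[(1R,4R)-4-bromo-1-hydroxy-3,3-dimethylcyclohexyl]methyl}-4-hydroxy-7-[(methoxyoxalyl)oxy]-4-methyloctahydro-7aH-indene-7a-carboxylic acid 4,7a-lactone
Conditions: H2 (1 atm), [Ir(cod)(PCy3)(py)]PF6 (5 mol %), CH2Cl2, 23 °C
Reagents that add atoms: none
Why: Homogeneous alkene hydrogenation with a cationic iridium catalyst that tolerates alkyl bromides delivers H2 to the trisubstituted cyclopentene from its convex face (that of C3a–H), the other face being roofed by C4 and C7 of the six-membered ring, so the CH2–ring A arm is pushed to the concave face and C3 is formed as R.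

Step 18
Reactants: 32 (3R,3aS,4S,7S,7aS)-3-{[(1R,4R)-4-bromo-1-hydroxy-3,3-dimethylcyclohexyl]methyl}-4-hydroxy-7-[(methoxyoxalyl)oxy]-4-methyloctahydro-7aH-indene-7a-carboxylic acid 4,7a-lactone
Product: 34 (3R,3aS,4S,7R,7aR)-7-bromo-3-{[(1R,4R)-4-bromo-1-hydroxy-3,3-dimethylcyclohexyl]methyl}-4-hydroxy-4-methyloctahydro-7aH-indene-7a-carboxylic acid 4,7a-lactone, via cesium oxalate 33 (not isolated)
Conditions: CsOH·H2O (1.0 equiv), THF/H2O, 0 °C; then Ir[dF(CF3)ppy]2(dtbbpy)PF6 (1 mol %), BrCCl3, MeCN, blue LEDs, 23 °C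
Reagents that add atoms: bromotrichloromethane, BrC(Cl)(Cl)Cl
Why: Selective saponification of the methyl ester gives the cesium oxalate, which the excited iridium photocatalyst oxidises, and loss of two CO2 gives the planar C7 radical whose axial face is blocked by C3 and the CH2–ring A arm (1,3-diaxial), so BrCCl3 transfers bromine from the lactone-bridge face to give the equatorial bromide cis to the lactone carbonyl, i.e. 7R (photoredox deoxygenative halogenation of an alkyl oxalate).

**Compound list**

1 | 3-methylbut-3-en-2-one | CC(=O)C(C)=C | starting material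
2 | 2-methyl-3-[(triisopropylsilyl)oxy]buta-1,3-diene | C=C(C)C(=C)O[Si](C(C)C)(C(C)C)C(C)C | intermediate
3 | 2-bromoprop-2-enal | C=C(Br)C=O | starting material
4 | (1R)-1-bromo-3-methyl-4-[(triisopropylsilyl)oxy]cyclohex-3-ene-1-carbaldehyde | CC1=C(O[Si](C(C)C)(C(C)C)C(C)C)CC[C@](Br)(C=O)C1 | intermediate
5 | [(1R)-1-bromo-3-methyl-4-[(triisopropylsilyl)oxy]cyclohex-3-en-1-yl]methanol | CC1=C(O[Si](C(C)C)(C(C)C)C(C)C)CC[C@](Br)(CO)C1 | intermediate (not isolated)
6 | (3S)-5-methyl-6-[(triisopropylsilyl)oxy]-1-oxaspiro[2.5]oct-5-ene | CC1=C(O[Si](C(C)C)(C(C)C)C(C)C)CC[C@@]2(CO2)C1 | intermediate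
7 | benzyltrimethylammonium (3S)-5-methyl-1-oxaspiro[2.5]oct-5-en-6-olate | C[N+](C)(C)Cc1ccccc1.CC1=C([O-])CC[C@@]2(CO2)C1 | intermediate (not isolated)
8 | (3S)-5,5-dimethyl-1-oxaspiro[2.5]octan-6-one | CC1(C)C[C@]2(CO2)CCC1=O | intermediate
9 | potassium (3S)-7,7-dimethyl-1-oxaspiro[2.5]oct-5-en-6-olate | [K+].CC1(C)C[C@]2(CO2)CC=C1[O-] | intermediate (not isolated)
10 | (3S)-7,7-dimethyl-1-oxaspiro[2.5]oct-5-en-6-yl trifluoromethanesulfonate | CC1(C)C[C@]2(CO2)CC=C1OS(=O)(=O)C(F)(F)F | intermediate
11 | (3S)-6-bromo-7,7-dimethyl-1-oxaspiro[2.5]oct-5-ene | CC1(C)C[C@]2(CO2)CC=C1Br | intermediate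
12 | (3S,6R)-6-bromo-5,5-dimethyl-1-oxaspiro[2.5]octane | CC1(C)C[C@]2(CO2)CC[C@H]1Br | intermediate
13 | 2-methoxy-5-methylbenzoic acid | COc1ccc(C)cc1C(=O)O | starting material
14 | (2R)-2-(methoxymethyl)pyrrolidine | COC[C@H]1CCCN1 | starting material
15 | 2-methoxy-5-methylbenzoyl chloride | COc1ccc(C)cc1C(=O)Cl | intermediate (not isolated)
16 | (2-methoxy-5-methylphenyl)[(2R)-2-(methoxymethyl)pyrrolidin-1-yl]methanone | COc1ccc(C)cc1C(=O)N1CCC[C@@H]1COC | intermediate
17 | 2-(2-bromoethyl)-1,3-dioxolane | BrCCC1OCCO1 | starting material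
18 | potassium (2-methoxy-5-methylcyclohexa-2,5-dien-1-ylidene)[(2R)-2-(methoxymethyl)pyrrolidin-1-yl]methanolate | [K+].COC1=CCC(C)=CC1=C([O-])N1CCC[C@@H]1COC | intermediate (not isolated)
19 | [(1S)-1-[2-(1,3-dioxolan-2-yl)ethyl]-2-methoxy-5-methylcyclohexa-2,5-dien-1-yl][(2R)-2-(methoxymethyl)pyrrolidin-1-yl]methanone | COC1=CCC(C)=C[C@]1(CCC1OCCO1)C(=O)N1CCC[C@@H]1COC | intermediate
20 | 3-[(1S)-1-{[(2R)-2-(methoxymethyl)pyrrolidin-1-yl]carbonyl}-3-methyl-6-oxocyclohex-2-en-1-yl]propanal | O=CCC[C@]1(C(=O)N2CCC[C@@H]2COC)C=C(C)CCC1=O | intermediate (not isolated)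
21 | iminium ether of 22 (lactone carbonyl oxygen replaced by the (2R)-2-(methoxymethyl)pyrrolidinium-1-ylidene group), trifluoroacetate salt | O[C@@H]2CC[C@@]34C(=[N+]5CCC[C@@H]5COC)O[C@@](C)(CCC3=O)[C@@H]24.[O-]C(=O)C(F)(F)F | intermediate (not isolated)
22 | (3R,3aR,4S,7aS)-3,4-dihydroxy-4-methyl-7-oxooctahydro-7aH-indene-7a-carboxylic acid 4,7a-lactone | O[C@@H]2CC[C@@]34C(=O)O[C@@](C)(CCC3=O)[C@@H]24 | intermediate
23 | (3R,3aR,4S,7aS)-4-hydroxy-4-methyl-7-oxo-3-[(triethylsilyl)oxy]octahydro-7aH-indene-7a-carboxylic acid 4,7a-lactone | CC[Si](CC)(CC)O[C@@H]2CC[C@@]34C(=O)O[C@@](C)(CCC3=O)[C@@H]24 | intermediate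
24 | (3R,3aR,4S,7S,7aS)-4,7-dihydroxy-4-methyl-3-[(triethylsilyl)oxy]octahydro-7aH-indene-7a-carboxylic acid 4,7a-lactone | CC[Si](CC)(CC)O[C@@H]2CC[C@@]34C(=O)O[C@@](C)(CC[C@@H]3O)[C@@H]24 | intermediate
25 | (3R,3aR,4S,7S,7aS)-4-hydroxy-7-[(methoxyoxalyl)oxy]-4-methyl-3-[(triethylsilyl)oxy]octahydro-7aH-indene-7a-carboxylic acid 4,7a-lactone | CC[Si](CC)(CC)O[C@@H]2CC[C@@]34C(=O)O[C@@](C)(CC[C@@H]3OC(=O)C(=O)OC)[C@@H]24 | intermediate
26 | (3R,3aR,4S,7S,7aS)-3,4-dihydroxy-7-[(methoxyoxalyl)oxy]-4-methyloctahydro-7aH-indene-7a-carboxylic acid 4,7a-lactone | O[C@@H]2CC[C@@]34C(=O)O[C@@](C)(CC[C@@H]3OC(=O)C(=O)OC)[C@@H]24 | intermediate (not isolated)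
27 | (3aS,4S,7S,7aS)-4-hydroxy-7-[(methoxyoxalyl)oxy]-4-methyl-3-oxooctahydro-7aH-indene-7a-carboxylic acid 4,7a-lactone | O=C2CC[C@@]34C(=O)O[C@@](C)(CC[C@@H]3OC(=O)C(=O)OC)[C@@H]24 | intermediate
28 | potassium C2=C3 enolate of 27 (configuration as in 27) | [K+].[O-]C2=CC[C@@]34C(=O)O[C@@](C)(CC[C@@H]3OC(=O)C(=O)OC)[C@@H]24 | intermediate (not isolated)
29 | (3aS,4S,7S,7aS)-4-hydroxy-7-[(methoxyoxalyl)oxy]-4-methyl-3-{[(trifluoromethyl)sulfonyl]oxy}-3a,4,5,6,7,7a-hexahydro-1H-indene-7a-carboxylic acid 4,7a-lactone | O=S(=O)(OC2=CC[C@@]34C(=O)O[C@@](C)(CC[C@@H]3OC(=O)C(=O)OC)[C@@H]24)C(F)(F)F | intermediate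
30 | (1S,4R)-4-bromo-1-(iodomethyl)-3,3-dimethylcyclohexan-1-ol | CC1(C)C[C@](O)(CI)CC[C@H]1Br | intermediate (not isolated)
31 | (3aS,4S,7S,7aS)-3-{[(1R,4R)-4-bromo-1-hydroxy-3,3-dimethylcyclohexyl]methyl}-4-hydroxy-7-[(methoxyoxalyl)oxy]-4-methyl-3a,4,5,6,7,7a-hexahydro-1H-indene-7a-carboxylic acid 4,7a-lactone | CC1(C)C[C@](O)(CC2=CC[C@@]34C(=O)O[C@@](C)(CC[C@@H]3OC(=O)C(=O)OC)[C@@H]24)CC[C@H]1Br | intermediate
32 | (3R,3aS,4S,7S,7aS)-3-{[(1R,4R)-4-bromo-1-hydroxy-3,3-dimethylcyclohexyl]methyl}-4-hydroxy-7-[(methoxyoxalyl)oxy]-4-methyloctahydro-7aH-indene-7a-carboxylic acid 4,7a-lactone | CC1(C)C[C@](O)(C[C@H]2CC[C@@]34C(=O)O[C@@](C)(CC[C@@H]3OC(=O)C(=O)OC)[C@@H]24)CC[C@H]1Br | intermediate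
33 | cesium salt of the C7 oxalic acid half ester corresponding to 32 | [Cs+].CC1(C)C[C@](O)(C[C@H]2CC[C@@]34C(=O)O[C@@](C)(CC[C@@H]3OC(=O)C(=O)[O-])[C@@H]24)CC[C@H]1Br | intermediate (not isolated)
34 | (3R,3aS,4S,7R,7aR)-7-bromo-3-{[(1R,4R)-4-bromo-1-hydroxy-3,3-dimethylcyclohexyl]methyl}-4-hydroxy-4-methyloctahydro-7aH-indene-7a-carboxylic acid 4,7a-lactone | CC1(C)C[C@](O)(C[C@H]2CC[C@@]34C(=O)O[C@@](C)(CC[C@H]3Br)[C@@H]24)CC[C@H]1Br | target

**Step count**

Total: 18 steps. Longest linear sequence: 11 steps (steps 8 to 18); the ring A branch is 7 steps (steps 1 to 7) before the union.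

**Three steps most likely to fail**

Step 16. The reductive coupling may be diverted by halogen-atom abstraction at the secondary C–Br bond of ring A, by reduction or homocoupling of the alkenyl triflate, or by β-elimination of hydroxide from the alkylnickel. The fallback replaces the radical cross-electrophile coupling by a palladium-catalysed Negishi coupling of a preformed organozinc. It sets out from 12 and 29 and returns at 31. Epoxide 12 is opened with LiI/AcOH to iodohydrin 30, now isolated, and the tertiary alcohol is silylated (Et3SiOTf, 2,6-lutidine) to {[(1S,4R)-4-bromo-1-(iodomethyl)-3,3-dimethylcyclohexyl]oxy}(triethyl)silane F1. Zinc dust with LiCl in THF inserts into the primary C–I bond to give the alkylzinc iodide F2, which is coupled with 29 using Pd(OAc)2 and 2-dicyclohexylphosphino-2′,6′-dimethoxybiphenyl to the silyl ether of 31, F3. Desilylation with HF·pyridine gives 31.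

Step 18. The secondary alkoxycarbonyl radical may be trapped before it loses CO2, or bromine-atom transfer to the C7 radical may show too little facial bias. The fallback makes the C7–Br bond by ionic displacement with inversion before the halves are joined. It sets out from 24 and returns at 34. The axial C7 alcohol of 24 is converted with Tf2O and pyridine into the 7-O-triflate F4, which is displaced in the same flask by Bu4NBr from the lactone face to give the equatorial bromide F5. Jones oxidation then gives the bromo ketone F6, and enol triflate formation as in step 15 gives the bromo enol triflate F7. The nickel coupling of step 16 with 12 gives the coupled bromo alkene F8, and hydrogenation as in step 17 gives 34.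

Step 10. The cationic cascade may be diverted into an acid-catalysed aldol closure between the ketone enol and the aldehyde, or into ene-type proton loss without lactonisation.

**Further compounds**

F1 | step 16 | {[(1S,4R)-4-bromo-1-(iodomethyl)-3,3-dimethylcyclohexyl]oxy}(triethyl)silane | CC1(C)C[C@](O[Si](CC)(CC)CC)(CI)CC[C@H]1Br
F2 | step 16 | {[(1S,4R)-4-bromo-3,3-dimethyl-1-[(triethylsilyl)oxy]cyclohexyl]methyl}(iodo)zinc | CC1(C)C[C@](O[Si](CC)(CC)CC)(C[Zn]I)CC[C@H]1Br
F3 | step 16 | triethylsilyl ether of 31 at the tertiary hydroxyl of ring A | CC1(C)C[C@](O[Si](CC)(CC)CC)(CC2=CC[C@@]34C(=O)O[C@@](C)(CC[C@@H]3OC(=O)C(=O)OC)[C@@H]24)CC[C@H]1Br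
F4 | step 18 | (3R,3aR,4S,7S,7aS)-4-hydroxy-4-methyl-3-[(triethylsilyl)oxy]-7-{[(trifluoromethyl)sulfonyl]oxy}octahydro-7aH-indene-7a-carboxylic acid 4,7a-lactone | CC[Si](CC)(CC)O[C@@H]2CC[C@@]34C(=O)O[C@@](C)(CC[C@@H]3OS(=O)(=O)C(F)(F)F)[C@@H]24
F5 | step 18 | (3R,3aR,4S,7R,7aR)-7-bromo-4-hydroxy-4-methyl-3-[(triethylsilyl)oxy]octahydro-7aH-indene-7a-carboxylic acid 4,7a-lactone | CC[Si](CC)(CC)O[C@@H]2CC[C@@]34C(=O)O[C@@](C)(CC[C@H]3Br)[C@@H]24
F6 | step 18 | (3aS,4S,7R,7aR)-7-bromo-4-hydroxy-4-methyl-3-oxooctahydro-7aH-indene-7a-carboxylic acid 4,7a-lactone | O=C2CC[C@@]34C(=O)O[C@@](C)(CC[C@H]3Br)[C@@H]24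
F7 | step 18 | (3aS,4S,7R,7aR)-7-bromo-4-hydroxy-4-methyl-3-{[(trifluoromethyl)sulfonyl]oxy}-3a,4,5,6,7,7a-hexahydro-1H-indene-7a-carboxylic acid 4,7a-lactone | O=S(=O)(OC2=CC[C@@]34C(=O)O[C@@](C)(CC[C@H]3Br)[C@@H]24)C(F)(F)F
F8 | step 18 | (3aS,4S,7R,7aR)-7-bromo-3-{[(1R,4R)-4-bromo-1-hydroxy-3,3-dimethylcyclohexyl]methyl}-4-hydroxy-4-methyl-3a,4,5,6,7,7a-hexahydro-1H-indene-7a-carboxylic acid 4,7a-lactone | CC1(C)C[C@](O)(CC2=CC[C@@]34C(=O)O[C@@](C)(CC[C@H]3Br)[C@@H]24)CC[C@H]1Br
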